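**Assumption:** the target has no stereocentre or stereogenic axis, so it is achiral and "single enantiomer" adds no stereochemical task; all SMILES are written without stereodescriptors. Compounds 1, 5 and 6 are taken as catalogue materials. The route is designed from known flavone chemistry and has not been run.

## Retrosynthetic overview

1. Target 13 ⇐ hydrogenolysis of the two B-ring benzyl ethers of 12 ⇐ chelation-directed 5-O-demethylation of hexamethoxyflavone 11.
2. Ring C of 11 (the only ring built) ⇐ cyclodehydration of 2-methoxy-1,3-diketone 10 ⇐ Baker–Venkataraman O→C acyl shift of aryl ester 9.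
3. Ester 9 ⇐ aroyl chloride 4 + o-hydroxy-ω-methoxyacetophenone 8; the 3-OMe comes in with the ω-methoxy ketone.
4. 8 ⇐ Friedel–Crafts acylation of pentamethoxybenzene 5 with methoxyacetyl chloride 6 with in-flask ortho-demethylation; 4 ⇐ methyl 4-O-methylgallate 1 (benzylation, saponification, chlorination).
5. Rings A and B are bought intact; ring C is formed last from the two halves.

## Route

**Step 1**
Reactants: 1 methyl 3,5-dihydroxy-4-methoxybenzoate
Product: 2 methyl 3,5-bis(benzyloxy)-4-methoxybenzoate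
Conditions: BnBr (2.4 equiv), K2CO3 (3 equiv), DMF, 60 °C
Reagents that add atoms: benzyl bromide, BrCc1ccccc1
Why: Williamson ether synthesis (SN2) on the two equivalent phenoxides; the ester is inert to carbonate and no stereocentre is involved.

**Step 2**
Reactants: 2 methyl 3,5-bis(benzyloxy)-4-methoxybenzoate
Product: 3 3,5-bis(benzyloxy)-4-methoxybenzoic acid
Conditions: 2 M NaOH aq, THF–MeOH, reflux; then HCl to pH 2
Reagents that add atoms: sodium hydroxide, [Na+].[OH-]
Why: Saponification (BAc2 ester hydrolysis); benzyl and methyl aryl ethers are stable to aqueous hydroxide.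

**Step 3**
Reactants: 3 3,5-bis(benzyloxy)-4-methoxybenzoic acid
Product: 4 3,5-bis(benzyloxy)-4-methoxybenzoyl chloride
Conditions: (COCl)2 (1.5 equiv), cat. DMF, CH2Cl2, 0 °C → rt; evaporate, use crude
Reagents that add atoms: oxalyl chloride, ClC(=O)C(=O)Cl
Why: DMF-catalysed (Vilsmeier-type) acid chloride formation gives only gaseous by-products and leaves the ethers untouched.

**Step 4**
Reactants: 5 pentamethoxybenzene; 6 methoxyacetyl chloride
Product: 8 1-(2-hydroxy-3,4,5,6-tetramethoxyphenyl)-2-methoxyethan-1-one, via 2-methoxy-1-(pentamethoxyphenyl)ethanone 7 (not isolated)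
Conditions: 6 (1.2 equiv), AlCl3 (2.5 equiv), Et2O, 0 °C → rt; then ice/2 M HCl
Reagents that add atoms: none
Why: Friedel–Crafts acylation at the only free ring position, then chelation-controlled AlCl3 cleavage of one of the two equivalent ortho-methoxy groups, so a single phenol results.

**Step 5**
Reactants: 4 3,5-bis(benzyloxy)-4-methoxybenzoyl chloride; 8 1-(2-hydroxy-3,4,5,6-tetramethoxyphenyl)-2-methoxyethan-1-one
Product: 9 2-(methoxyacetyl)-3,4,5,6-tetramethoxyphenyl 3,5-bis(benzyloxy)-4-methoxybenzoate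
Conditions: 4 (1.2 equiv), pyridine, DMAP (0.1 equiv), 80 °C
Reagents that add atoms: none
Why: DMAP-catalysed nucleophilic acyl substitution (Einhorn-type O-aroylation); the acylpyridinium is reactive enough for the hindered, hydrogen-bonded phenol.

**Step 6**
Reactants: 9 2-(methoxyacetyl)-3,4,5,6-tetramethoxyphenyl 3,5-bis(benzyloxy)-4-methoxybenzoate
Product: 11 3',5'-bis(benzyloxy)-3,5,6,7,8,4'-hexamethoxyflavone, via 2-methoxy-1,3-diketone 10 (not isolated)
Conditions: powdered KOH (3 equiv), pyridine, 60 °C; AcOH/ice quench; crude 10, NaOAc, AcOH, reflux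
Reagents that add atoms: none
Why: Baker–Venkataraman rearrangement (intramolecular Claisen-type O→C aroyl transfer through the ketone enolate) followed by cyclodehydration to the chromen-4-one; the enolisable C-2 centre of 10 becomes sp2, so no stereocentre remains.

**Step 7**
Reactants: 11 3',5'-bis(benzyloxy)-3,5,6,7,8,4'-hexamethoxyflavone
Product: 12 3',5'-bis(benzyloxy)-5-hydroxy-3,6,7,8,4'-pentamethoxyflavone
Conditions: anhydrous AlCl3 (6 equiv), MeCN, rt; then 2% HCl aq, 60 °C, 20 min
Reagents that add atoms: none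
Why: Lewis-acid aryl methyl ether cleavage directed by the six-membered Al chelate between the 4-C=O and the peri 5-OMe, which in MeCN reacts well before the 3-, 6-, 7-, 8-, 4'-OMe groups and the benzyl ethers.

**Step 8**
Reactants: 12 3',5'-bis(benzyloxy)-5-hydroxy-3,6,7,8,4'-pentamethoxyflavone
Product: 13 5,3',5'-trihydroxy-3,6,7,8,4'-pentamethoxyflavone
Conditions: H2 (1 atm), 10% Pd/C, EtOAc–MeOH (1:1), rt
Reagents that add atoms: none
Why: Catalytic hydrogenolysis cleaves only the benzylic C–O bonds; aryl methyl ethers and the tetrasubstituted chromone C2=C3 bond survive at 1 atm and rt.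

## Compound list

1 | methyl 3,5-dihydroxy-4-methoxybenzoate | COC(=O)c1cc(O)c(OC)c(O)c1 | starting material
2 | methyl 3,5-bis(benzyloxy)-4-methoxybenzoate | COC(=O)c1cc(OCc2ccccc2)c(OC)c(OCc2ccccc2)c1 | intermediate
3 | 3,5-bis(benzyloxy)-4-methoxybenzoic acid | OC(=O)c1cc(OCc2ccccc2)c(OC)c(OCc2ccccc2)c1 | intermediate
4 | 3,5-bis(benzyloxy)-4-methoxybenzoyl chloride | ClC(=O)c1cc(OCc2ccccc2)c(OC)c(OCc2ccccc2)c1 | intermediate
5 | pentamethoxybenzene | COc1cc(OC)c(OC)c(OC)c1OC | starting material
6 | methoxyacetyl chloride | COCC(Cl)=O | starting material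
7 | 2-methoxy-1-(2,3,4,5,6-pentamethoxyphenyl)ethan-1-one | COCC(=O)c1c(OC)c(OC)c(OC)c(OC)c1OC | intermediate
8 | 1-(2-hydroxy-3,4,5,6-tetramethoxyphenyl)-2-methoxyethan-1-one | COCC(=O)c1c(O)c(OC)c(OC)c(OC)c1OC | intermediate
9 | 2-(methoxyacetyl)-3,4,5,6-tetramethoxyphenyl 3,5-bis(benzyloxy)-4-methoxybenzoate | COCC(=O)c1c(OC(=O)c2cc(OCc3ccccc3)c(OC)c(OCc3ccccc3)c2)c(OC)c(OC)c(OC)c1OC | intermediate
10 | 1-[3,5-bis(benzyloxy)-4-methoxyphenyl]-3-(2-hydroxy-3,4,5,6-tetramethoxyphenyl)-2-methoxypropane-1,3-dione (racemic, enolisable C-2) | COC(C(=O)c1cc(OCc2ccccc2)c(OC)c(OCc2ccccc2)c1)C(=O)c1c(O)c(OC)c(OC)c(OC)c1OC | intermediate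
11 | 3',5'-bis(benzyloxy)-3,5,6,7,8,4'-hexamethoxyflavone | COc1c(OCc2ccccc2)cc(-c2oc3c(OC)c(OC)c(OC)c(OC)c3c(=O)c2OC)cc1OCc1ccccc1 | intermediate
12 | 3',5'-bis(benzyloxy)-5-hydroxy-3,6,7,8,4'-pentamethoxyflavone | COc1c(OCc2ccccc2)cc(-c2oc3c(OC)c(OC)c(OC)c(O)c3c(=O)c2OC)cc1OCc1ccccc1 | intermediate
13 | 5,3',5'-trihydroxy-3,6,7,8,4'-pentamethoxyflavone | COc1c(O)cc(-c2oc3c(OC)c(OC)c(OC)c(O)c3c(=O)c2OC)cc1O | target

## Step count and risks

Total steps: 8. Longest linear sequence: 7 (steps 1, 2, 3, 5, 6, 7, 8 from compound 1); the A-ring branch from 5 is 5 steps (4, 5, 6, 7, 8).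

**Risk 1, step 4.** AlCl3 may over-demethylate (second ortho-OMe or the side-chain OMe) or degrade the very electron-rich arene. The fallback sets out from 5 and comes back to the route at 8. Deprotonate 5 at its single C–H, flanked by two methoxy groups, with n-BuLi/TMEDA in THF at 0 °C (directed ortho-metalation) to give (2,3,4,5,6-pentamethoxyphenyl)lithium F1. Acylate F1 with the Weinreb amide N,2-dimethoxy-N-methylacetamide (−78 → 0 °C, NH4Cl quench) to give 7, now isolated. Then cleave one ortho-methoxy group in a separate chelation-controlled step with BCl3 (1.1 equiv, CH2Cl2, −78 → 0 °C) to give 8.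

**Risk 2, step 6.** The hindered, electron-rich ester 9 may be hydrolysed by KOH faster than it rearranges, or diketone 10 may cyclise sluggishly. The fallback sets out from 8 (with 3 and 4) and comes back at 11, bypassing 9 and 10, by an Allan–Robinson condensation. Make 3,5-bis(benzyloxy)-4-methoxybenzoic anhydride F2 from 3 and 4 (pyridine, CH2Cl2), and potassium 3,5-bis(benzyloxy)-4-methoxybenzoate F3 from 3 and KOH. Fuse 8 with F2 (3 equiv) and F3 at 175–180 °C under reduced pressure, then reflux briefly in aqueous-ethanolic KOH to destroy excess anhydride; this gives 11 directly.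

**Risk 3, step 7.** AlCl3 may partly remove benzyl groups or also attack the 3- or 6-OMe, giving mixtures. The fallback sets out from 11 and comes back at the target 13 by reversing the order of the two deprotections. Hydrogenolyse 11 first (H2, Pd/C, EtOAc–MeOH) to 3',5'-dihydroxy-3,5,6,7,8,4'-hexamethoxyflavone F4. Then cleave only the 5-OMe with a Brønsted acid (33% HBr in AcOH, rt), where protonation of the 4-carbonyl activates just the peri methoxy group, to give 13.

## Further compounds

F1 | step 4 | (2,3,4,5,6-pentamethoxyphenyl)lithium | [Li]c1c(OC)c(OC)c(OC)c(OC)c1OC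
F2 | step 6 | 3,5-bis(benzyloxy)-4-methoxybenzoic anhydride | O=C(OC(=O)c1cc(OCc2ccccc2)c(OC)c(OCc2ccccc2)c1)c1cc(OCc2ccccc2)c(OC)c(OCc2ccccc2)c1
F3 | step 6 | potassium 3,5-bis(benzyloxy)-4-methoxybenzoate | [K+].[O-]C(=O)c1cc(OCc2ccccc2)c(OC)c(OCc2ccccc2)c1
F4 | step 7 | 3',5'-dihydroxy-3,5,6,7,8,4'-hexamethoxyflavone | COc1c(O)cc(-c2oc3c(OC)c(OC)c(OC)c(OC)c3c(=O)c2OC)cc1O
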